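**Assumption:** the target SMILES has no stereodescriptor and no stereocentre, so the compound is made as drawn and no stereochemistry has to be set.

## Retrosynthetic overview

1. Asterelin A ⇒ furan C–O closure (cyclodehydration of a 2,2'-dioxygenated biaryl, merged with global O-demethylation) ⇒ 18-membered riccardin-type biaryl macrocycle 10.
2. 10 ⇒ biaryl C–C bond by intramolecular dehydrogenative phenol–arene coupling (this closes the macrocycle) ⇒ acyclic perrottetin-type bis(bibenzyl) 9.
3. 9 ⇒ Wittig/hydrogenation ⇒ aldehyde 3 + 3-(benzyloxy)benzyl unit; 3 ⇒ Ullmann diaryl ether ⇒ pterostilbene + 3-bromo-4-methoxybenzaldehyde.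
4. Ring order: acyclic diaryl ether → macrocycle by C–C phenol coupling → furan by C–O closure. This follows the biogenetic sequence bibenzyl → perrottetin type → riccardin type → dibenzofuran. The extra ring-A oxygen comes in with pterostilbene, so the furan closes by loss of water rather than by a second dehydrogenation.

Ring labels used below: A = 3,5-dioxygenated ring, B = mono-phenol ring (becomes the second furan-fused ring), C = 4-oxy-3-aryloxy ring, D = para-phenylene.

## Route

Step 1
Reactants: 1 pterostilbene; 2 3-bromo-4-methoxybenzaldehyde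
Product: 3 3-{4-[(E)-2-(3,5-dimethoxyphenyl)ethenyl]phenoxy}-4-methoxybenzaldehyde
Conditions: CuI (10 mol %), picolinic acid (20 mol %), K3PO4 (2 equiv), DMSO, 90 °C, Ar
Reagents that add atoms: none
Why: Ligand-accelerated Ullmann diaryl ether synthesis joins the only phenol of 1 to the only C–Br of 2 (the classical bromide for perrottetin/marchantin-type ethers); aldehyde and stilbene are inert under these conditions.

Step 2
Reactants: 3 aldehyde from step 1; 4 3-(benzyloxy)benzyl bromide; 5 triphenylphosphine
Product: 8 benzyl-protected bis-stilbene (new C=C as E/Z mixture), via phosphonium bromide 6 (not isolated), via ylide 7 (not isolated)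
Conditions: 4 + PPh3, THF, reflux; then t-BuOK, 0 °C; then 3, 0 °C → rt
Reagents that add atoms: none
Why: One-pot phosphonium formation and Wittig olefination: the benzylic bromide quaternises PPh3, t-BuOK gives the semi-stabilised ylide, and this olefinates the single aldehyde; the E/Z ratio is irrelevant because the alkene is saturated next.

Step 3
Reactants: 8 benzyl-protected bis-stilbene
Product: 9 3-[2-(3-{4-[2-(3,5-dimethoxyphenyl)ethyl]phenoxy}-4-methoxyphenyl)ethyl]phenol
Conditions: H2 (1 atm), 10% Pd/C, EtOAc–MeOH, rt
Reagents that add atoms: none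
Why: Catalytic hydrogenation saturates both stilbene C=C bonds and hydrogenolyses the benzyl ether in one operation, leaving ring B as the only free phenol; aryl methyl ethers and the diaryl ether survive.

Step 4
Reactants: 9 acyclic bis(bibenzyl) mono-phenol
Product: 10 18-membered macrocyclic biaryl (new bond: ring A C-2, ortho to its CH2CH2, to ring B C-6, ortho to OH and para to its CH2CH2)
Conditions: FeCl3 (20 mol %), t-BuOOt-Bu (1.5 equiv), HFIP, rt, syringe-pump addition of 9 to 1 mM final concentration
Reagents that add atoms: none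
Why: Proposed new method: Fe(III) binds and oxidises the only free phenol (ring B) to a phenoxyl radical, which is trapped at its ortho carbon C-6 by C-2 of ring A, by far the most nucleophilic arene present and one whose two activated positions are equivalent, then loss of e−/H+ rearomatises; ortho attack is expected over para because C-4 sits next to the tether and would give a tighter 16-membered ring, whereas C-6 gives the 18-membered riccardin-type ring; the closest known reaction types are the intermolecular iron-catalysed oxidative phenol–arene cross-dehydrogenative coupling in HFIP and oxidative phenol-coupling macrocyclisations to biaryl cyclophanes.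

Step 5
Reactants: 10 macrocyclic biaryl
Product: 12 asterelin A, via tetraphenol 11 (not isolated)
Conditions: 48% aq HBr, AcOH, 120 °C, Ar
Reagents that add atoms: none
Why: Acidic aryl methyl ether cleavage gives tetraphenol 11; its resorcinol ring is protonated at the biaryl carbon, the ring-B phenol adds to the adjacent C–OH carbon and water is lost (cyclodehydration of a 2,2'-dihydroxybiaryl to a dibenzofuran); the para OH cannot reach and is retained.

## Compound list

1 | pterostilbene, (E)-4-[2-(3,5-dimethoxyphenyl)ethenyl]phenol | COc1cc(OC)cc(/C=C/c2ccc(O)cc2)c1 | starting material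
2 | 3-bromo-4-methoxybenzaldehyde | COc1ccc(C=O)cc1Br | starting material
3 | 3-{4-[(E)-2-(3,5-dimethoxyphenyl)ethenyl]phenoxy}-4-methoxybenzaldehyde | COc1cc(OC)cc(/C=C/c2ccc(Oc3cc(C=O)ccc3OC)cc2)c1 | intermediate
4 | 3-(benzyloxy)benzyl bromide | BrCc1cccc(OCc2ccccc2)c1 | starting material
5 | triphenylphosphine | c1ccc(cc1)P(c1ccccc1)c1ccccc1 | starting material
6 | [3-(benzyloxy)benzyl]triphenylphosphonium bromide | [Br-].C(c1cccc(OCc2ccccc2)c1)[P+](c1ccccc1)(c1ccccc1)c1ccccc1 | intermediate
7 | [3-(benzyloxy)benzylidene]triphenylphosphorane | C(=P(c1ccccc1)(c1ccccc1)c1ccccc1)c1cccc(OCc2ccccc2)c1 | intermediate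
8 | 1-{4-[(E)-2-(3,5-dimethoxyphenyl)ethenyl]phenoxy}-2-methoxy-5-{2-[3-(benzyloxy)phenyl]ethenyl}benzene, E/Z mixture at the second alkene | COc1cc(OC)cc(/C=C/c2ccc(Oc3cc(C=Cc4cccc(OCc5ccccc5)c4)ccc3OC)cc2)c1 | intermediate
9 | 3-[2-(3-{4-[2-(3,5-dimethoxyphenyl)ethyl]phenoxy}-4-methoxyphenyl)ethyl]phenol | COc1cc(OC)cc(CCc2ccc(Oc3cc(CCc4cccc(O)c4)ccc3OC)cc2)c1 | intermediate
10 | macrocyclic biaryl: 9 with a C–C bond between C-2 of the 3,5-dimethoxyphenyl ring and C-6 of the phenol ring (ortho to OH, para to its chain) | COc1cc2c(-c3ccc(cc3O)CCc3ccc(OC)c(c3)Oc3ccc(cc3)CC2)c(OC)c1 | intermediate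
11 | macrocyclic tetraphenol: 10 with all three OMe groups as OH | Oc1cc2c(-c3ccc(cc3O)CCc3ccc(O)c(c3)Oc3ccc(cc3)CC2)c(O)c1 | intermediate
12 | asterelin A | Oc1cc2c3c(c1)oc1cc(ccc13)CCc1ccc(O)c(c1)Oc1ccc(cc1)CC2 | target

## Step count and risks

Total steps: 5. Longest linear sequence: 5 (1 → 3 → 8 → 9 → 10 → 12).

**Most likely to fail, first: step 4.** The phenol may couple at its para carbon (C-4) instead of C-6, rings B and C may close to a 9,10-dihydrophenanthrene, or the material may oligomerise. The fallback fixes both coupling sites with halogens and closes the macrocycle reductively. It sets out from aldehyde 3 and comes back at tetraphenol 11. Commercial 4-bromo-3-methoxybenzyl bromide and PPh3 (5) are heated in THF to give (4-bromo-3-methoxybenzyl)triphenylphosphonium bromide F1. t-BuOK converts this into (4-bromo-3-methoxybenzylidene)triphenylphosphorane F2, which olefinates 3 to the bis-stilbene aryl bromide F3. Diimide (TsNHNH2, NaOAc, THF–H2O, reflux) saturates both alkenes without touching C–Br and gives the bibenzyl aryl bromide F4. NBS (1 equiv, MeCN, 0 °C) brominates only the most electron-rich ring, at the position between the chain and an OMe, to give the dibromide F5. Ni(cod)2/2,2'-bipyridine (DMF–toluene, 60 °C, high dilution) then forms the biaryl bond by reductive aryl–aryl coupling, giving the macrocyclic tetramethyl ether F6. Under the step 5 conditions F6 loses all four methyl groups to give 11 and then 12.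

**Second: step 5.** Planarising the biaryl inside the macrocycle may be slow, or the hot acid may degrade the electron-rich phenols. The fallback replaces the acid dehydration by a metal-catalysed C–O coupling. It sets out from 10 and comes back at 12. Tf2O/pyridine (CH2Cl2, 0 °C) converts the single phenol of 10 into the aryl triflate F7. BBr3 (CH2Cl2, −78 °C → rt) cleaves the three methyl ethers without touching the triflate and gives the triflate triol F8. Pd(OAc)2/t-BuXPhos with K3PO4 (toluene, 100 °C) then closes the furan by intramolecular O-arylation: only the ring-A hydroxyl ortho to the biaryl bond can reach the C–OTf carbon, which gives 12.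

**Third: step 1.** The bromide is ortho-methoxylated and only weakly activated, so the Ullmann coupling may stall, or the aldehyde may suffer. The fallback makes the diaryl ether by SNAr and builds ring A last. It sets out from ylide 7 (generated from 4 and 5 as in step 2) and comes back at 9. Ylide 7, with one extra equivalent of t-BuOK for the phenol, olefinates commercial isovanillin to 5-{2-[3-(benzyloxy)phenyl]ethenyl}-2-methoxyphenol F9. F9 displaces fluoride from 4-fluorobenzaldehyde (K2CO3, DMF, 140 °C) to give 4-(5-{2-[3-(benzyloxy)phenyl]ethenyl}-2-methoxyphenoxy)benzaldehyde F10. Commercial (3,5-dimethoxybenzyl)triphenylphosphonium bromide and t-BuOK give (3,5-dimethoxybenzylidene)triphenylphosphorane F11, which olefinates F10 to the bis-stilbene as a mixture of alkene isomers F12. F12 has the constitution of 8, and hydrogenation under the step 3 conditions gives 9.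

## Further compounds

F1 | step 4 | (4-bromo-3-methoxybenzyl)triphenylphosphonium bromide | [Br-].COc1cc(C[P+](c2ccccc2)(c2ccccc2)c2ccccc2)ccc1Br
F2 | step 4 | (4-bromo-3-methoxybenzylidene)triphenylphosphorane | COc1cc(C=P(c2ccccc2)(c2ccccc2)c2ccccc2)ccc1Br
F3 | step 4 | bis-stilbene aryl bromide (second alkene E/Z) | COc1cc(OC)cc(/C=C/c2ccc(Oc3cc(C=Cc4ccc(Br)c(OC)c4)ccc3OC)cc2)c1
F4 | step 4 | bibenzyl aryl bromide | COc1cc(OC)cc(CCc2ccc(Oc3cc(CCc4ccc(Br)c(OC)c4)ccc3OC)cc2)c1
F5 | step 4 | dibromide (second Br on the dimethoxy ring, between chain and OMe) | COc1cc(OC)c(Br)c(CCc2ccc(Oc3cc(CCc4ccc(Br)c(OC)c4)ccc3OC)cc2)c1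
F6 | step 4 | macrocyclic biaryl tetramethyl ether (O-methyl ether of 10) | COc1cc2c(-c3ccc(cc3OC)CCc3ccc(OC)c(c3)Oc3ccc(cc3)CC2)c(OC)c1
F7 | step 5 | aryl triflate of 10 | COc1cc2c(-c3ccc(cc3OS(=O)(=O)C(F)(F)F)CCc3ccc(OC)c(c3)Oc3ccc(cc3)CC2)c(OC)c1
F8 | step 5 | triflate triol (F7 with the three OMe groups as OH) | Oc1cc2c(-c3ccc(cc3OS(=O)(=O)C(F)(F)F)CCc3ccc(O)c(c3)Oc3ccc(cc3)CC2)c(O)c1
F9 | step 1 | 5-{2-[3-(benzyloxy)phenyl]ethenyl}-2-methoxyphenol (E/Z) | COc1ccc(C=Cc2cccc(OCc3ccccc3)c2)cc1O
F10 | step 1 | 4-(5-{2-[3-(benzyloxy)phenyl]ethenyl}-2-methoxyphenoxy)benzaldehyde (E/Z) | COc1ccc(C=Cc2cccc(OCc3ccccc3)c2)cc1Oc1ccc(C=O)cc1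
F11 | step 1 | (3,5-dimethoxybenzylidene)triphenylphosphorane | COc1cc(OC)cc(C=P(c2ccccc2)(c2ccccc2)c2ccccc2)c1
F12 | step 1 | bis-stilbene with the constitution of 8, E/Z mixture at both alkenes | COc1cc(OC)cc(C=Cc2ccc(Oc3cc(C=Cc4cccc(OCc5ccccc5)c4)ccc3OC)cc2)c1
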